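A small charge of free monomer, 0.010 M, can leave the free state in two ways: into chains or into the dormant form. Count the fraction left, not the fraction made.

all flasks: free monomer 0.010 M

|  | initiator | temperature | remark | time |
|---|---|---|---|---|
| north-west | 1.4 mol% | 0 °C | run made earlier |  |
| north | 2.2 mol% | 15 °C | run made earlier |  |
| midnight | 1 mol% | 25 °C |  | 40 min |
| spring | 1 mol% | 5 °C |  | 40 min |

- north-west (time / min: monomer in chains / %, free monomer / %): 40.0: 31, 47; 80.0: 51, 25; 150: 60, 6; 180: 60, 4
- north (time / min: monomer in chains / %, free monomer / %): 6.00: 10, 65; 12.0: 26, 38; 30.0: 42, 13; 80.0: 50, 8

(each reading ± 2 percentage points)

* the best flask by amount of monomer in chains, in percent of the free monomer charged; "all alike" if 1.5 percentage points covers them all (midnight / spring / all alike)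
* amount of monomer in chains at the end, in percent of the free monomer charged, midnight
* amount of monomer in chains at the end, in percent of the free monomer charged, spring

- the earlier runs were read with a standard deviation of 2 percentage points
- candidate steps: free monomer <-> dormant form; free monomer + living end -> monomer in chains + living end; free monomer + initiator -> living end + monomer in chains; 2 living end <-> resting dimer

First question: of what has left, how much stands in chains? The north-west run at 40.0 min reads 31% in chains and 47% free, which gives 0.585. Call monomer in chains over the fraction no longer free the chain share. The north run reads 0.483 at 30.0 min. Both are readings, with scatter. Take 0.5 for both new flasks as a rough guess: each holds less initiator than either run, so neither reading carries over directly.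

Second question: how much stays free in spring? Take minus the natural logarithm of the fraction left, divided by time. This pseudo-first-order loss constant reads 0.0189 /min at 0 °C and 0.0806 /min at 15 °C. Spring lies a third of the way up in temperature, and the two runs differ in initiator too, so my rough figure is 0.0306 /min. My estimate for spring is then 29.4% free and 35.3% in chains.

Third question: where does midnight stop? Extend the trend to 0.212 /min. The loss half-life is then 3.27 min, far shorter than 40 min, so expect a balance. Late readings put free monomer at 0.100 and 0.160 of everything outside chains. Extended, that is 0.219. My estimate for midnight is then 12.3% free and 43.9% in chains, more than my estimate for spring.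

The forecast differs: spring best, 24% for midnight, 30% for spring. Its words: “Spring probably wins, though uncertainly.”

The flasks give 41.1% for midnight and 31.5% for spring, so midnight is best.

    free monomer ⇌ dormant form (K = 2.00, k = 0.180 /min, Ea = 90.0 kJ/mol, ΔH = −61.0 kJ/mol)
    free monomer + living end → monomer in chains + living end, rate k2*[living end]*[free monomer] (k = 2100 /M/min, Ea = 44.0 kJ/mol)
    free monomer + initiator → living end + monomer in chains (k = 8.50 /M/min, Ea = 38.0 kJ/mol)
    2 living end ⇌ resting dimer (K = 96000 /M, k = 3000 /M/min, Ea = 52.0 kJ/mol, ΔH = −11.0 kJ/mol)
    (constants at 25 °C)

In spring, the half-life of free monomer toward chains at 14.6 min is of like size to the 48.3 min relaxation half-life with the dormant form, both ways together, and the chain share ends at 0.487, beside 0.501 in midnight, while free monomer stands at 35.3% against 17.9%. The north-west run read a chain share of 0.585 at 40.0 min; the same flask as spring with 2.5 mol% of initiator ends with 24% free and a chain share of 0.636, above that of spring, and holds 48.3% in chains.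

The numbers in the tables were computed on assumed constants; noise was put on by code.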